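**Retrosynthetic overview**

- The target is a perbrominated catechol ring (ring A: C1–OH, C2–C5 Br, C6–OAr) whose second oxygen carries a 2-bromophenyl group (ring B). The free phenol is masked as its methyl ether until the last step.
- The strategy rests on ring B, where the ether oxygen (C1) and the only bromine (C2) sit on adjacent carbons. Both bonds are cut at once, giving benzyne, the tetrabromoguaiacolate oxygen nucleophile and an electrophilic bromine donor.
- Ring A comes from guaiacol by exhaustive bromination. The benzyne precursor comes from 2-bromophenol by O-silylation, retro-Brook shift and triflation.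
- No ring is formed. Both benzene rings are bought intact: ring A is perbrominated first, the rings are then joined through oxygen with simultaneous ortho-bromination of ring B, and the phenol is unmasked last. The target has no stereogenic element.

Key step: step 6

**Route**

Step 1
Reactants: 1 guaiacol (2-methoxyphenol)
Product: 2 3,4,5,6-tetrabromoguaiacol (2,3,4,5-tetrabromo-6-methoxyphenol)
Conditions: Br2 (6 equiv), FeBr3 (cat.), CHCl3, 0 °C to 45 °C; aq Na2S2O3 work-up
Reagents that add atoms: bromine, BrBr
Why: Electrophilic aromatic bromination, in which the OH and OMe donors activate all four free ring positions and excess Br2 with FeBr3 should also force the last, most hindered position next to OMe to react.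

Step 2
Reactants: 3 2-bromophenol
Product: 4 (2-bromophenoxy)trimethylsilane
Conditions: HMDS (0.6 equiv), neat, 80 °C; volatiles removed in vacuo
Reagents that add atoms: hexamethyldisilazane, C[Si](C)(C)N[Si](C)(C)C
Why: O-Silylation of a phenol with hexamethyldisilazane, driven by loss of ammonia, should give the aryl silyl ether without any salt by-product.

Step 3
Reactants: 4 (2-bromophenoxy)trimethylsilane
Product: 7 2-(trimethylsilyl)phenol, via (2-lithiophenoxy)trimethylsilane 5 (not isolated), via lithium 2-(trimethylsilyl)phenoxide 6 (not isolated)
Conditions: n-BuLi (1.1 equiv), THF, −78 °C to rt; then sat. aq NH4Cl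
Reagents that add atoms: none
Why: Bromine–lithium exchange gives the ortho-lithiated silyl ether, which undergoes the anionic 1,3 O-to-C silyl shift (retro-Brook rearrangement) driven by formation of the more stable phenoxide, and mild protonation then frees the phenol.

Step 4
Reactants: 7 2-(trimethylsilyl)phenol
Product: 8 2-(trimethylsilyl)phenyl trifluoromethanesulfonate
Conditions: Tf2O (1.2 equiv), pyridine (1.5 equiv), CH2Cl2, 0 °C
Reagents that add atoms: trifluoromethanesulfonic anhydride, O=S(=O)(OS(=O)(=O)C(F)(F)F)C(F)(F)F
Why: Standard O-triflation of a phenol, under fluoride-free and non-nucleophilic conditions that leave the aryl C–Si bond untouched.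

Step 5
Reactants: 2 3,4,5,6-tetrabromoguaiacol
Product: 9 potassium 2,3,4,5-tetrabromo-6-methoxyphenoxide
Conditions: KH (1.05 equiv, oil-free), THF, 0 °C to rt; filtered under Ar, concentrated, dried in vacuo
Reagents that add atoms: potassium hydride, [K+].[H-]
Why: Irreversible acid–base reaction of the acidic polybromophenol with KH, whose only by-product is H2, so the dry salt carries no proton donor into the next step.

Step 6
Reactants: 9 potassium 2,3,4,5-tetrabromo-6-methoxyphenoxide; 8 2-(trimethylsilyl)phenyl trifluoromethanesulfonate; 10 bromopentafluorobenzene
Product: 13 1,2,3,4-tetrabromo-5-(2-bromophenoxy)-6-methoxybenzene, via benzyne 11 (not isolated), via 2-aryloxyphenylpotassium 12 (not isolated)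
Conditions: 8 (1.0 equiv), 9 (1.5 equiv), 10 (4 equiv, present from the start), KF (spray-dried, 2.5 equiv), 18-crown-6 (dried, 4 equiv), THF, 0 °C to rt; then H2O
Reagents that add atoms: bromopentafluorobenzene (compound 10), Fc1c(F)c(F)c(Br)c(F)c1F
Why: Proposed new method: fluoride attacks silicon of 8 and expels triflate to release benzyne 11, the crown-separated phenoxide 9 adds through oxygen to the strained triple bond, and the resulting ortho aryl anion 12 takes electrophilic bromine from 10 through a halogen-bonded transition state, leaving the stabilised, weakly nucleophilic pentafluorophenyl anion. The closest known reaction types are the three-component bromothiolation of arynes (sulfur nucleophile, bromopentafluorobenzene as bromine donor, KF/18-crown-6) and the fluoride-mediated O-arylation of phenols, electron-poor and ortho-substituted ones included, by silylaryl triflates; the step merges the two. No ring is closed and no stereocentre is created. Benzyne is symmetrical, so there is no regiochemical choice, and the adjacent placement of O and Br on ring B follows from addition across the former triple bond. The selectivity needed is bromine transfer to 12 in preference to protonation (which would give the bromine-free ether) or to bromide loss from a polybromoaryl anion (a second aryne); it is secured by the absence of any O–H or N–H donor (KH-derived salt, dried KF and crown ether), by the large excess of the fast bromine donor and by the low temperature. Should 12 instead pick up the neighbouring ortho bromine of ring A, ring B is still ortho-brominated and the relocated anion on ring A is re-brominated by 10, so both pathways should end at 13.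

Step 7
Reactants: 13 1,2,3,4-tetrabromo-5-(2-bromophenoxy)-6-methoxybenzene
Product: 15 2,3,4,5-tetrabromo-6-(2-bromophenoxy)phenol (target CNP0324984.0), via aryloxydibromoborane 14 (not isolated)
Conditions: BBr3 (3 equiv), CH2Cl2, −78 °C to rt; then H2O, 0 °C
Reagents that add atoms: none
Why: Lewis-acid ether cleavage in which BBr3 binds the methoxy oxygen and bromide attacks the methyl carbon by SN2, while the diaryl ether offers no sp3 carbon and the aryl bromides are inert, so hydrolysis of the aryloxyborane should release only the desired phenol.

**Compound list**

1 | guaiacol (2-methoxyphenol) | COc1ccccc1O | starting material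
2 | 3,4,5,6-tetrabromoguaiacol (2,3,4,5-tetrabromo-6-methoxyphenol) | COc1c(O)c(Br)c(Br)c(Br)c1Br | intermediate
3 | 2-bromophenol | Oc1ccccc1Br | starting material
4 | (2-bromophenoxy)trimethylsilane | C[Si](C)(C)Oc1ccccc1Br | intermediate
5 | (2-lithiophenoxy)trimethylsilane | C[Si](C)(C)Oc1ccccc1[Li] | intermediate
6 | lithium 2-(trimethylsilyl)phenoxide | C[Si](C)(C)c1ccccc1[O-].[Li+] | intermediate
7 | 2-(trimethylsilyl)phenol | C[Si](C)(C)c1ccccc1O | intermediate
8 | 2-(trimethylsilyl)phenyl trifluoromethanesulfonate | C[Si](C)(C)c1ccccc1OS(=O)(=O)C(F)(F)F | intermediate
9 | potassium 2,3,4,5-tetrabromo-6-methoxyphenoxide | COc1c([O-])c(Br)c(Br)c(Br)c1Br.[K+] | intermediate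
10 | bromopentafluorobenzene | Fc1c(F)c(F)c(Br)c(F)c1F | starting material
11 | benzyne | C1=CC=CC#C1 | intermediate
12 | 2-(2,3,4,5-tetrabromo-6-methoxyphenoxy)phenylpotassium | COc1c(Br)c(Br)c(Br)c(Br)c1Oc1cccc[c-]1.[K+] | intermediate
13 | 1,2,3,4-tetrabromo-5-(2-bromophenoxy)-6-methoxybenzene | COc1c(Br)c(Br)c(Br)c(Br)c1Oc1ccccc1Br | intermediate
14 | dibromo[2,3,4,5-tetrabromo-6-(2-bromophenoxy)phenoxy]borane | BrB(Br)Oc1c(Br)c(Br)c(Br)c(Br)c1Oc1ccccc1Br | intermediate
15 | 2,3,4,5-tetrabromo-6-(2-bromophenoxy)phenol | Oc1c(Br)c(Br)c(Br)c(Br)c1Oc1ccccc1Br | target

**Step count**

Total steps: 7. Longest linear sequence: 5 steps (2-bromophenol 3 through steps 2, 3, 4, 6 and 7).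

**Steps most likely to fail**

1. Step 6 (proposed three-component aryloxy-bromination). Capture of benzyne by the hindered, weakly basic phenoxide may be too slow, so that the aryne is consumed by fluoride or by the pentafluorophenyl anion. The aryl anion may also be protonated before bromine transfer, and the phenoxide may attack the para fluorine of the bromine donor. The fallback uses known chemistry, sets out from 2 and comes back at 13, bypassing steps 2 to 6. 1-Bromo-2-iodobenzene would be oxidised with mCPBA and TsOH·H2O in MeCN and the hypervalent iodine species captured by 1,3,5-trimethoxybenzene to give (2-bromophenyl)(2,4,6-trimethoxyphenyl)iodonium tosylate F1. Metal-free O-arylation of 2 with F1 (K2CO3, MeCN or toluene, about 50 °C) should then transfer the 2-bromophenyl group by ligand coupling at iodine, the electron-rich trimethoxyphenyl group acting as the non-transferred ligand, and give 13 with the ring B bromine already in place.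

2. Step 1 (exhaustive bromination). Substitution may stop before the last, hindered position next to the methoxy group, or the methyl ether may be partly cleaved by the HBr that builds up under forcing conditions. The fallback sets out from 1 and comes back at 2. Guaiacol would be brominated with excess Br2 in AcOH and the mixture then heated with 48% aq HBr, so that ether cleavage is made deliberate and complete. This should give the symmetrical 3,4,5,6-tetrabromocatechol F2, whose four ring positions brominate readily. Desymmetrising mono-O-methylation of F2 (MeI 1.0 equiv, Li2CO3, DMF, 40 °C), which stops at the monoether because only the first, hydrogen-bond-stabilised phenoxide forms under the weak base, should then return 2.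

3. Step 7 (demethylation). Lewis-acid cleavage of the doubly flanked methoxy group may be incomplete, or prolonged exposure to BBr3 may start to attack the diaryl ether. The fallback sets out from 13 and comes back at 15. The cleavage would be moved from electrophilic activation at oxygen to nucleophilic SN2 attack at the methyl carbon: LiCl in DMF at about 120 °C should displace the tetrabromo-aryloxide, a very good leaving group, and give lithium 2,3,4,5-tetrabromo-6-(2-bromophenoxy)phenoxide F3. Cold dilute HCl would then give 15. The temperature is kept moderate so that the phenoxide does not close onto ring B with loss of bromide.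

**Further compounds**

F1 | step 6 | (2-bromophenyl)(2,4,6-trimethoxyphenyl)iodonium tosylate | COc1cc(OC)c([I+]c2ccccc2Br)c(OC)c1.Cc1ccc(S(=O)(=O)[O-])cc1
F2 | step 1 | 3,4,5,6-tetrabromocatechol | Oc1c(O)c(Br)c(Br)c(Br)c1Br
F3 | step 7 | lithium 2,3,4,5-tetrabromo-6-(2-bromophenoxy)phenoxide | [Li+].[O-]c1c(Br)c(Br)c(Br)c(Br)c1Oc1ccccc1Br
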